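The data were computed with constants of no real substance; the scatter is artificial.

Run Tuesday's flask slowly in your head, and count turns of one enzyme rather than millimoles.

in all of them: enzyme 10 µM

| run | starting material | second substrate | remark |
|---|---|---|---|
| Tuesday's | 20 mM | 36 mM | the very flask that is asked about, followed so far |
| Friday's | 40 mM | 36 mM | run made earlier |
| flask | 20 mM | 36.0 mM |  |

| run | time / min | target / % |
|---|---|---|
| Tuesday's | 0.200 | 5.4 |
| Tuesday's | 0.333 | 9.4 |
| Tuesday's | 0.500 | 14.1 |
| Tuesday's | 0.833 | 22.3 |
| Tuesday's | 1.50 | 37.8 |
| Tuesday's | 2.50 | 57.2 |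
| Friday's | 0.417 | 6.4 |
| Friday's | 0.667 | 10.2 |
| Friday's | 1.00 | 14.7 |
| Friday's | 2.00 | 28.3 |
| Friday's | 3.00 | 38.2 |
| Friday's | 5.00 | 54.6 |

(standard deviation of a reading: 0.3 percentage points)

* factor on the rate of making target when 10% of the starting material are converted if enzyme is charged twice over
* factor on the rate when 10% of the starting material are converted if enzyme is charged at 100 µM instead

- no earlier run changes the charge of enzyme; that part of a forecast is a guess

Begin with the first instants. Between 0.200 min and 0.500 min, a stretch that brackets 10% conversion, Tuesday's target climbs at 5.80 mM min⁻¹. Divide by the 10 µM of enzyme charged to get w = 9.67 s⁻¹, and call w, the rate of making target per enzyme charged, the turnover frequency. It is a reading, with 0.3 percentage points on each point behind it. One turn then takes 0.103 s, far shorter than the 0.200 min of the first reading, by which Tuesday's flask has made 108 targets per enzyme charged.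

Now look at the middle. Friday's run, with 40 mM of starting material, reads w = 9.49 s⁻¹ between 0.417 min and 1.00 min, close to Tuesday's value.

Then go to the end of Tuesday's run. Between 1.50 min and 2.50 min, w reads 6.47 s⁻¹, lower than at the start, with 8.56 mM of starting material left at the last reading.

No run changes the enzyme, so my own reckoning rests on an assumption: hold w fixed at fixed conversion, and the factors are 2 for doubling and 10.0 for 100 µM. The forecast has the same centres, 2 (1.6 to 2.3) and 10 (5 to 12), and reasons: “At fixed conversion, composition is the same, so the rate should scale with active enzyme”.

The flask gives 1.69 and 4.91, the second below the forecast's centre.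

    second substrate + starting complex ⇌ ternary complex (K = 70.0 L mol⁻¹, k = 2100 L mol⁻¹ s⁻¹)
    2 starting complex ⇌ resting dimer, settled at all times (K = 2.50 × 10⁵ L mol⁻¹)
    starting material + enzyme ⇌ starting complex (K = 52.0 L mol⁻¹, k = 36000 L mol⁻¹ s⁻¹)
    ternary complex → enzyme + target (k = 38.0 s⁻¹)

At 0.500 min Tuesday's flask holds its catalyst as enzyme 27.1%, starting complex 23.0%, ternary complex 23.5% and resting dimer 26.4%, an off-cycle resting state counted as two per dimer, and w over the last step's constant 38 s⁻¹ reads 25.4% as ternary complex. By 5.00 min that flask has enzyme at 77.9% and resting dimer at 5.54%. Carry Tuesday's reading of w, with its scatter, to the flask with 100 µM of enzyme: scaled by the factor 4.91 and by 10 µM over 100 µM, it estimates w near 10% conversion at roughly 4.75 s⁻¹, and so roughly 12.5% of the catalyst charged as ternary complex.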